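Hold the partner molarity nearly fixed and, in the runs so far, the fraction of the charge that has become isomer of the product barely moves: oak and maple, at 0.438 M and 0.450 M of partner, read 13.8 % and 13.2 % at 80.0 s, though maple carries 0.15 M of substrate and oak 0.073 M.

| flask | substrate | partner | remark | time |
|---|---|---|---|---|
| ash | 0.073 M | 3 equiv | run made earlier |  |
| larch | 0.073 M | 1.5 equiv | run made earlier |  |
| oak | 0.073 M | 6 equiv | run made earlier |  |
| maple | 0.15 M | 3 equiv | run made earlier |  |
| amber | 0.073 M (fed, over 80 s) | 3.00 equiv | all else is in the flask from the start; the feed brings no volume worth counting | 2.0 min |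
| violet | 0.073 M | 3.00 equiv (fed, over 80 s) | all else is in the flask from the start; the feed brings no volume worth counting | 2.0 min |
| ochre | 0.073 M | 3.00 equiv | everything together at the start | 2.0 min |

| run | time / s | isomer of the product / % | target / % |
|---|---|---|---|
| ash | 10.0 | 0.1 | 0 |
| ash | 12.0 | 0.4 | 0.6 |
| ash | 20.0 | 0.3 | 1.0 |
| ash | 30.0 | 1.0 | 2.6 |
| ash | 50.0 | 4.0 | 6.2 |
| ash | 80.0 | 11.0 | 9.8 |
| larch | 10.0 | 0 | 0.1 |
| larch | 20.0 | 0.2 | 0.6 |
| larch | 30.0 | 0.6 | 1.5 |
| larch | 40.0 | 1.4 | 3.3 |
| larch | 50.0 | 2.2 | 4.0 |
| larch | 60.0 | 3.8 | 5.6 |
| larch | 80.0 | 7.9 | 7.4 |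
| oak | 10.0 | 0.1 | 0.7 |
| oak | 20.0 | 0 | 1.5 |
| oak | 30.0 | 1.3 | 3.6 |
| oak | 40.0 | 2.8 | 5.8 |
| oak | 50.0 | 5.3 | 7.9 |
| oak | 60.0 | 7.8 | 8.8 |
| oak | 80.0 | 13.8 | 10.2 |
| maple | 10.0 | 0.3 | 0.8 |
| maple | 20.0 | 0.2 | 1.9 |
| maple | 40.0 | 2.9 | 5.6 |
| maple | 80.0 | 13.2 | 10.9 |

(scatter of a reading: 0.3 percentage points)



- the flask that comes out highest in amount of isomer of the product, in percent of the substrate charged; "all alike" if 1.5 percentage points covers them all (amber / violet / ochre / all alike)
- amount of isomer of the product at the end, in percent of the substrate charged, amber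
- amount of isomer of the product at the end, in percent of the substrate charged, violet
- amount of isomer of the product at the end, in percent of the substrate charged, ochre

1. So substrate looks pseudo-first-order: each portion runs its own clock, and you can read amber off the ash curve. Define the mean age of the charge as the end time less half the feed time: 80.0 s. Ash reads 11.0 % of the charge at that age, so that is your first figure for amber.

2. Objection: the ash curve bends upward. Its gain rises from 0.00150 /s to 0.00233 /s of the charge, so old portions gain more than young ones lose. Put amber a little above 11.0 %.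

3. Ochre is the ash recipe, carried on. The last ash slope gives 20.3 % at the end, and the bend pushes that up. As estimates, that ochre figure stands 9.3 percentage points above the first amber figure, more than the margin, so I expect ochre to lead amber by more than the margin.

4. Violet: the partner ramp gives, by the end, the same partner exposure as ash at 80.0 s. Objection: larch, with half the partner of ash, still reads 7.9 % against 11.0 %, so partner doesn't set the whole pace. I put violet somewhat above amber, well under ochre.

5. The forecast says ochre, with 12 % for amber, 20 % for violet and 23 % for ochre, holding that “low early partner only delays things by roughly 10 s”. I charge violet 40.0 s instead, so we part there.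

6. The flasks give 22.3 % in ochre, 13.7 % in violet and 11.5 % in amber, so ochre is highest.

    target → over-reaction product (k = 0.0190 /s)
    intermediate B → target (k = 0.0170 /s)
    partner + intermediate A ⇌ intermediate C (K = 7.40 /M, k = 0.0170 /M/s)
    target ⇌ isomer of the product (K = 5.00, k = 0.0370 /s)
    intermediate A → intermediate B (k = 0.0190 /s)
    substrate + partner → intermediate A (k = 0.260 /M/s)

7. Amber stands 0.50 points above the ash reading at the mean age, violet 2.7 points above it. Neither they nor ochre are at rest at the end. Left ten times as long, the feed delay in amber and violet shrinks from 33.3 % of the elapsed time to 3.33 %. Isomer of the product falls to 7.03 % in amber, 6.77 % in violet and 6.45 % in ochre, so ochre's lead of 11 points over amber turns into amber standing 0.58 points ahead, while over-reaction product reaches 91.1 % in ochre.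

The data are simulated from invented constants; scatter was added.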